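## Retrosynthetic overview

1. Target 17 ⇐ aldehyde 16 (NaBH4) ⇐ dibenzyl ether 15 (BCl3) ⇐ diaryl ether C5–O bond by SNAr of the 5-OH of phthalide 9 on aryl fluoride 14, whose fluorine is flanked by CHO and CO2Me.
2. Phthalide 9 (ring B with its lactone) is not taken from an arene: it is built from the acyclic ynone carbonate 5 and dimethyl methylmalonate 6 in one anionic cascade (step 4).
3. Enabling feature (phthalide locants): C7a lies between the phenolic carbon C7 and the lactone carbonyl C1, and O5/O7 are meta. Ring B is therefore the enol form of a 2-alkoxycyclohexene-1,3-dione carrying a β-keto-lactone at C7a, so C7a≡C3a can be the alkyne of an ynone (C7 = ketone) whose allenolate carbon C7a attacks the carbonate carbon C1 already bound to O2–C3.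
4. Order of ring formation: the furanone (lactone) ring through the C1–C7a bond, then benzene ring B through a C5–C6 Claisen closure and loss of the blocking CO2Me, both in step 4. Ring A is bought as 3-fluoro-5-methylphenol and elaborated by bromination, benzylation, ortho-lithiation/formylation and carbonylation.
5. Fragment 5 comes in three steps from THP-protected propargyl alcohol and the Weinreb amide of benzyloxyacetic acid.

Key step: step 4

Assumption: the target has no stereogenic element; the tetrahydropyranyl compounds (1, 3 and the THP-bearing fallback compounds) are racemates and the two sp3 centres of the transient compound 8 are erased on aromatization, so no stereocontrol is needed anywhere.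

## Route

Step 1
Reactants: 1 2-(prop-2-yn-1-yloxy)oxane; 2 2-(benzyloxy)-N-methoxy-N-methylacetamide
Product: 3 1-(benzyloxy)-5-(oxan-2-yloxy)pent-3-yn-2-one
Conditions: 1, n-BuLi, THF, −78 °C; then 2, −78 → 0 °C; aq. NH4Cl
Reagents that add atoms: none
Why: Weinreb ketone synthesis, in which the lithium acetylide adds once to the N-methoxy-N-methylamide and the chelated tetrahedral adduct collapses only on work-up, so over-addition and conjugate addition to the ynone are excluded.

Step 2
Reactants: 3 1-(benzyloxy)-5-(oxan-2-yloxy)pent-3-yn-2-one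
Product: 4 1-(benzyloxy)-5-hydroxypent-3-yn-2-one
Conditions: PPTS (cat.), MeOH, 25 °C
Reagents that add atoms: none
Why: Acid-catalysed acetal exchange (THP cleavage) with methanol is mild enough to leave the ynone and the benzyl ether untouched.

Step 3
Reactants: 4 1-(benzyloxy)-5-hydroxypent-3-yn-2-one
Product: 5 5-(benzyloxy)-4-oxopent-2-yn-1-yl methyl carbonate
Conditions: ClCO2Me, pyridine, CH2Cl2, −20 → 0 °C
Reagents that add atoms: methyl chloroformate, COC(=O)Cl
Why: O-acylation of the primary propargylic alcohol by a chloroformate (carbonate formation) places the future lactone carbonyl carbon on O2 before any C–C bond is made.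

Step 4
Reactants: 5 5-(benzyloxy)-4-oxopent-2-yn-1-yl methyl carbonate; 6 dimethyl 2-methylpropanedioate
Product: 9 6-(benzyloxy)-5,7-dihydroxy-4-methyl-2-benzofuran-1(3H)-one, via acylbutenolide malonate 7 (not isolated), via blocked cyclohexenedione ester 8 (not isolated)
Conditions: 6 (1.2 equiv), NaH, THF, 0 °C; 5 added slowly, −40 → 0 °C; then KOt-Bu (2.2 equiv), 0 → 25 °C; MeOH, 40 °C; 1 M HCl
Reagents that add atoms: none
Why: Proposed new method: the sodium enolate of 6 should add to the ynone β-carbon (C3a) of 5 to give a linear allenolate whose central carbon (future C7a) has its reactive lobe in the plane of the C3a substituents, so it is acylated by the tethered carbonate carbon (C1) in a 5-(enolexo)-exo-trig closure that forms the C1–C7a bond and the furanone ring of 7 with loss of methoxide; tert-butoxide then enolizes the only ketone α-carbon (C6), which attacks one of the two geminal esters in a 6-(enolendo)-exo-trig Claisen closure to give 8, and the liberated methoxide cleaves the remaining ester on the quaternary C4 (retro-Claisen) so that the ring tautomerizes to the resorcinol 9. The closest known reaction types are Michael-initiated ring closure, the tandem conjugate addition–Dieckmann sequence and the base-mediated malonate–alkynone annulation to resorcinols; what is new is the interception of the allenolate by a carbonate, so that the lactone carbonyl is attached by C–C bond formation. No stereocentre has to be controlled, because C4 and C6 of 8 become sp2 on aromatization. The step needs C- rather than O-acylation of the allenolate, which the geometry secures (O-attack would require a cyclic allene); conjugate rather than carbonyl addition, which the soft malonate anion secures; and a single mode of benzannulation, which is secured because C6 is the only enolizable carbon beside the ketone and the two esters on C4 are equivalent. Slow addition of 5 to a slight excess of the enolate should keep the liberated methoxide from competing for the ynone.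

Step 5
Reactants: 10 3-fluoro-5-methylphenol
Product: 11 4-bromo-3-fluoro-5-methylphenol
Conditions: NBS, MeCN, −10 → 0 °C
Reagents that add atoms: N-bromosuccinimide, O=C1CCC(=O)N1Br
Why: Electrophilic aromatic bromination, in which the hydroxyl group directs para to a position also activated by the adjacent fluorine and methyl groups, and NBS in acetonitrile favours para over ortho attack.

Step 6
Reactants: 11 4-bromo-3-fluoro-5-methylphenol
Product: 12 5-(benzyloxy)-2-bromo-1-fluoro-3-methylbenzene
Conditions: BnBr, K2CO3, DMF, 25 °C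
Reagents that add atoms: benzyl bromide, BrCc1ccccc1
Why: Williamson ether synthesis on the phenoxide with a reactive benzylic halide.

Step 7
Reactants: 12 5-(benzyloxy)-2-bromo-1-fluoro-3-methylbenzene
Product: 13 6-(benzyloxy)-3-bromo-2-fluoro-4-methylbenzaldehyde
Conditions: LDA (commercial solution), THF, −78 °C; DMF, −78 °C; aq. NH4Cl
Reagents that add atoms: N,N-dimethylformamide, CN(C)C=O
Why: Directed ortho-metalation, in which the C–H flanked by fluorine and the benzyloxy group is by far the most acidic, the amide base does not undergo bromine–lithium exchange, and the aryllithium is stable at −78 °C and is formylated by DMF.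

Step 8
Reactants: 13 6-(benzyloxy)-3-bromo-2-fluoro-4-methylbenzaldehyde
Product: 14 methyl 4-(benzyloxy)-2-fluoro-3-formyl-6-methylbenzoate
Conditions: Pd(OAc)2, Xantphos, CO (3 bar), Et3N, MeOH/toluene, 90 °C
Reagents that add atoms: carbon monoxide, [C-]#[O+]; methanol, CO
Why: Palladium-catalysed alkoxycarbonylation of the aryl bromide (oxidative addition, CO insertion, methanolysis of the acyl-palladium), to which aldehyde, aryl fluoride and benzyl ether are inert.

Step 9
Reactants: 9 6-(benzyloxy)-5,7-dihydroxy-4-methyl-2-benzofuran-1(3H)-one; 14 methyl 4-(benzyloxy)-2-fluoro-3-formyl-6-methylbenzoate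
Product: 15 methyl 4-(benzyloxy)-2-{[6-(benzyloxy)-7-hydroxy-4-methyl-1-oxo-1,3-dihydro-2-benzofuran-5-yl]oxy}-3-formyl-6-methylbenzoate
Conditions: K2CO3 (1.1 equiv), DMSO, 60–70 °C
Reagents that add atoms: none
Why: Nucleophilic aromatic substitution by addition–elimination, in which the fluorine of 14 is activated by the ortho-formyl and ortho-ester groups, and one equivalent of base ionizes the more acidic, non-chelated 5-OH of 9 (para to the lactone carbonyl) while the 7-OH stays hydrogen-bonded to that carbonyl.

Step 10
Reactants: 15 methyl 4-(benzyloxy)-2-{[6-(benzyloxy)-7-hydroxy-4-methyl-1-oxo-1,3-dihydro-2-benzofuran-5-yl]oxy}-3-formyl-6-methylbenzoate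
Product: 16 methyl 2-[(6,7-dihydroxy-4-methyl-1-oxo-1,3-dihydro-2-benzofuran-5-yl)oxy]-3-formyl-4-hydroxy-6-methylbenzoate
Conditions: BCl3, pentamethylbenzene, CH2Cl2, −78 → −40 °C; MeOH quench
Reagents that add atoms: none
Why: Lewis-acid debenzylation of aryl benzyl ethers at low temperature, with the benzyl cation trapped by pentamethylbenzene (Friedel–Crafts scavenging), should leave methyl ester, lactone, aldehyde and diaryl ether intact.

Step 11
Reactants: 16 methyl 2-[(6,7-dihydroxy-4-methyl-1-oxo-1,3-dihydro-2-benzofuran-5-yl)oxy]-3-formyl-4-hydroxy-6-methylbenzoate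
Product: 17 methyl 2-[(6,7-dihydroxy-4-methyl-1-oxo-1,3-dihydro-2-benzofuran-5-yl)oxy]-4-hydroxy-3-(hydroxymethyl)-6-methylbenzoate
Conditions: NaBH4, THF/MeOH, 0 °C; aq. NH4Cl (pH 6)
Reagents that add atoms: none
Why: Chemoselective borohydride reduction of the aryl aldehyde, which at 0 °C should not touch the hindered methyl ester or the phthalide lactone.

## Compound list

1 | 2-(prop-2-yn-1-yloxy)oxane (racemic) | C#CCOC1CCCCO1 | starting material
2 | 2-(benzyloxy)-N-methoxy-N-methylacetamide | CON(C)C(=O)COCc1ccccc1 | starting material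
3 | 1-(benzyloxy)-5-(oxan-2-yloxy)pent-3-yn-2-one (racemic) | O=C(COCc1ccccc1)C#CCOC1CCCCO1 | intermediate
4 | 1-(benzyloxy)-5-hydroxypent-3-yn-2-one | O=C(COCc1ccccc1)C#CCO | intermediate
5 | 5-(benzyloxy)-4-oxopent-2-yn-1-yl methyl carbonate | COC(=O)OCC#CC(=O)COCc1ccccc1 | intermediate
6 | dimethyl 2-methylpropanedioate (dimethyl methylmalonate) | COC(=O)C(C)C(=O)OC | starting material
7 | dimethyl 2-{4-[(benzyloxy)acetyl]-5-oxo-2,5-dihydrofuran-3-yl}-2-methylpropanedioate | COC(=O)C(C)(C(=O)OC)C1=C(C(=O)COCc2ccccc2)C(=O)OC1 | intermediate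
8 | methyl 6-(benzyloxy)-4-methyl-1,5,7-trioxo-1,3,4,5,6,7-hexahydro-2-benzofuran-4-carboxylate (stereoisomer and enol mixture) | COC(=O)C1(C)C(=O)C(OCc2ccccc2)C(=O)C2=C1COC2=O | intermediate
9 | 6-(benzyloxy)-5,7-dihydroxy-4-methyl-2-benzofuran-1(3H)-one | Cc1c(O)c(OCc2ccccc2)c(O)c2C(=O)OCc12 | intermediate
10 | 3-fluoro-5-methylphenol | Cc1cc(O)cc(F)c1 | starting material
11 | 4-bromo-3-fluoro-5-methylphenol | Cc1cc(O)cc(F)c1Br | intermediate
12 | 5-(benzyloxy)-2-bromo-1-fluoro-3-methylbenzene | Cc1cc(OCc2ccccc2)cc(F)c1Br | intermediate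
13 | 6-(benzyloxy)-3-bromo-2-fluoro-4-methylbenzaldehyde | Cc1cc(OCc2ccccc2)c(C=O)c(F)c1Br | intermediate
14 | methyl 4-(benzyloxy)-2-fluoro-3-formyl-6-methylbenzoate | COC(=O)c1c(C)cc(OCc2ccccc2)c(C=O)c1F | intermediate
15 | methyl 4-(benzyloxy)-2-{[6-(benzyloxy)-7-hydroxy-4-methyl-1-oxo-1,3-dihydro-2-benzofuran-5-yl]oxy}-3-formyl-6-methylbenzoate | COC(=O)c1c(C)cc(OCc2ccccc2)c(C=O)c1Oc1c(C)c2COC(=O)c2c(O)c1OCc1ccccc1 | intermediate
16 | methyl 2-[(6,7-dihydroxy-4-methyl-1-oxo-1,3-dihydro-2-benzofuran-5-yl)oxy]-3-formyl-4-hydroxy-6-methylbenzoate | COC(=O)c1c(C)cc(O)c(C=O)c1Oc1c(C)c2COC(=O)c2c(O)c1O | intermediate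
17 | methyl 2-[(6,7-dihydroxy-4-methyl-1-oxo-1,3-dihydro-2-benzofuran-5-yl)oxy]-4-hydroxy-3-(hydroxymethyl)-6-methylbenzoate | COC(=O)c1c(C)cc(O)c(CO)c1Oc1c(C)c2c(c(O)c1O)C(=O)OC2 | target

## Step count and risks

Total steps: 11. Longest linear sequence: 7 steps (steps 1, 2, 3, 4, 9, 10, 11; the ring A branch, steps 5–8 and 9–11, is equally long).

Steps most likely to fail:

1. Step 4 (Proposed new method). What may go wrong: the allenolate may be protonated or consumed by oligomerization before it is acylated, or retro-Michael and O-centred pathways may outrun the Claisen closure, so that the cascade stalls before aromatization. The fallback uses known chemistry only and sets out from 3 (with 6). The classical base-mediated malonate–alkynone annulation (NaOMe, MeOH, reflux: Michael addition, then Claisen cyclization through the only ketone α-carbon) should lead by way of methyl 3-(benzyloxy)-1-methyl-2,4-dioxo-6-[(oxan-2-yloxy)methyl]cyclohex-5-ene-1-carboxylate F1, which is saponified and decarboxylated in the same flask (aqueous NaOH, 60 °C, then pH 5), to the resorcinol 2-(benzyloxy)-4-methyl-5-[(oxan-2-yloxy)methyl]benzene-1,3-diol F2. Kolbe–Schmitt carboxylation (KHCO3, CO2, DMF, 110 °C) at the single free ring position, ortho to one hydroxyl and para to the other, should give 3-(benzyloxy)-2,4-dihydroxy-5-methyl-6-[(oxan-2-yloxy)methyl]benzoic acid F3. p-TsOH in MeOH then removes the THP group and the hydroxy acid lactonizes, which brings the sequence back to the route at 9.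

2. Step 9. What may go wrong: arylation at the chelated O7 or at both phenol oxygens, and slow addition of a di-ortho-substituted phenoxide to a di-ortho-substituted fluoroarene, so that the aldehyde degrades under prolonged basic heating. The fallback is a protecting-group relay that sets out from 9. MOMCl (1.05 equiv) and i-Pr2NEt at 0 °C should protect only the non-chelated hydroxyl to give 6-(benzyloxy)-7-hydroxy-5-(methoxymethoxy)-4-methyl-2-benzofuran-1(3H)-one F4. BnBr and K2CO3 in DMF at 60 °C then give 6,7-bis(benzyloxy)-5-(methoxymethoxy)-4-methyl-2-benzofuran-1(3H)-one F5, and HCl in MeOH frees the single phenol of 6,7-bis(benzyloxy)-5-hydroxy-4-methyl-2-benzofuran-1(3H)-one F6. This phenol can be coupled with 14 under more forcing SNAr conditions (Cs2CO3, DMSO, 90 °C) without regiochemical ambiguity to give methyl 4-(benzyloxy)-2-{[6,7-bis(benzyloxy)-4-methyl-1-oxo-1,3-dihydro-2-benzofuran-5-yl]oxy}-3-formyl-6-methylbenzoate F7. BCl3 with pentamethylbenzene removes all three benzyl groups, which brings the sequence back to the route at 16.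

3. Step 11. What may go wrong: stable borate chelates of the catechol may retain the product, and the new ortho-hydroxybenzylic hydroxyl may be lost through an ortho-quinone methide during work-up. The fallback reverses the order of the last two operations and sets out from 15. NaBH4 in THF/MeOH at 0 °C reduces the aldehyde while both benzyl ethers are still in place and no catechol is present, giving methyl 4-(benzyloxy)-2-{[6-(benzyloxy)-7-hydroxy-4-methyl-1-oxo-1,3-dihydro-2-benzofuran-5-yl]oxy}-3-(hydroxymethyl)-6-methylbenzoate F8. Brief neutral hydrogenolysis (H2, 1 atm, Pd/C, EtOAc, 25 °C) then comes back to the route at 17.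

## Further compounds

F1 | step 4 | methyl 3-(benzyloxy)-1-methyl-2,4-dioxo-6-[(oxan-2-yloxy)methyl]cyclohex-5-ene-1-carboxylate | COC(=O)C1(C)C(=O)C(OCc2ccccc2)C(=O)C=C1COC1CCCCO1
F2 | step 4 | 2-(benzyloxy)-4-methyl-5-[(oxan-2-yloxy)methyl]benzene-1,3-diol | Cc1c(O)c(OCc2ccccc2)c(O)cc1COC1CCCCO1
F3 | step 4 | 3-(benzyloxy)-2,4-dihydroxy-5-methyl-6-[(oxan-2-yloxy)methyl]benzoic acid | Cc1c(O)c(OCc2ccccc2)c(O)c(C(=O)O)c1COC1CCCCO1
F4 | step 9 | 6-(benzyloxy)-7-hydroxy-5-(methoxymethoxy)-4-methyl-2-benzofuran-1(3H)-one | COCOc1c(C)c2COC(=O)c2c(O)c1OCc1ccccc1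
F5 | step 9 | 6,7-bis(benzyloxy)-5-(methoxymethoxy)-4-methyl-2-benzofuran-1(3H)-one | COCOc1c(C)c2COC(=O)c2c(OCc3ccccc3)c1OCc1ccccc1
F6 | step 9 | 6,7-bis(benzyloxy)-5-hydroxy-4-methyl-2-benzofuran-1(3H)-one | Cc1c(O)c(OCc2ccccc2)c(OCc2ccccc2)c2C(=O)OCc12
F7 | step 9 | methyl 4-(benzyloxy)-2-{[6,7-bis(benzyloxy)-4-methyl-1-oxo-1,3-dihydro-2-benzofuran-5-yl]oxy}-3-formyl-6-methylbenzoate | COC(=O)c1c(C)cc(OCc2ccccc2)c(C=O)c1Oc1c(C)c2COC(=O)c2c(OCc3ccccc3)c1OCc1ccccc1
F8 | step 11 | methyl 4-(benzyloxy)-2-{[6-(benzyloxy)-7-hydroxy-4-methyl-1-oxo-1,3-dihydro-2-benzofuran-5-yl]oxy}-3-(hydroxymethyl)-6-methylbenzoate | COC(=O)c1c(C)cc(OCc2ccccc2)c(CO)c1Oc1c(C)c2COC(=O)c2c(O)c1OCc1ccccc1
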